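Numbering is that of the clerodanes: ring A = C1–C5 and C10, ring B = C5–C10, chain C11–C16, methyls C17 (on C8), C18 (on C4), C19 (on C5), C20 (on C9); β is the face that carries H-10.
Cuts: the C15 ester; C12–C13 (sp3–sp2 coupling with a (Z)-3-iodobut-2-ene-1,4-diol unit); then ring B at C7–C8, C5–C6 and C9–C10. This leaves ring A as 2-methylcyclohex-2-enone (its carbonyl is C4), C6–C7 as a vinyl sulfone, and C17–C8=C9(C20)–C11–C12 as a (Z)-allylic sulfoxide.
Enabling feature: C8 bears a methyl and lies between the ring methylene C7 and the quaternary C9. A sulfinyl group on C17 can therefore first carry C9 to C10 as an allyl anion and then, as a vinyl sulfoxide, make C8 the acceptor for a carbanion at C7 six atoms away (C7–C6–C5–C10–C9–C8); C–S reduction afterwards leaves C17 as the methyl and C7 as the methylene.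
Forward order: sulfoxide; one-flask annulation onto ring A that ends with the C7–C8 closure of ring B; C4 ketone to C3=C4–C18; one reductive step removes both sulfur groups and the benzyl ether; C12 iodide, Suzuki–Miyaura coupling for C12–C13, acylation at O15, desilylation at O16.
Stereochemistry: the sulfur stereocentre (tartrate-controlled sulfoxidation) and the (Z)-alkene set C9 and C10, C5 follows by anti alkylation, C8 by the chair closure; the 13,14-alkene geometry comes from trans-hydroalumination/iodination and a stereoretentive coupling.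

Key step: step 5

Remark: the sense in which the sulfinyl group selects the enone face is assumed to be that of the lithium-chelated transition state with the tolyl group turned away from the enone, which calls for the (S)-sulfoxide; were the sense opposite, the (R)-sulfoxide from the other enantiomer of diethyl tartrate would be used and nothing else would change.

Step 1
Reactants: 1 4-(benzyloxy)but-1-yne
Product: 3 alkynol 5-(benzyloxy)pent-2-yn-1-ol, via lithium acetylide 2 (not isolated)
Conditions: n-BuLi, THF, −78 °C; (CH2O)n, −78 °C to rt; aq NH4Cl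
Reagents that add atoms: formaldehyde (from paraformaldehyde), C=O
Why: Addition of the lithium acetylide to formaldehyde (alkynylation of an aldehyde) gives the propargylic alcohol whose hydroxyl directs the next step, and no stereocentre is formed.

Step 2
Reactants: 3 alkynol 5-(benzyloxy)pent-2-yn-1-ol
Product: 4 (Z)-5-(benzyloxy)-3-methylpent-2-en-1-ol
Conditions: MeMgBr (5 equiv), Fe(acac)3 (10 mol %), THF, −78 to 0 °C; aq NH4Cl
Reagents that add atoms: methylmagnesium bromide, C[Mg]Br
Why: Iron-catalysed, alkoxide-directed syn-carbomagnesiation of the propargylic alcohol should put the methyl on the distal alkyne carbon and magnesium next to the carbinol, so that protonation leaves the benzyloxyethyl chain cis to CH2OH, the (Z)-geometry that later becomes the C9 configuration.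

Step 3
Reactants: 4 (Z)-5-(benzyloxy)-3-methylpent-2-en-1-ol
Product: 5 (Z)-5-(benzyloxy)-3-methylpent-2-en-1-yl 4-methylphenyl sulfide
Conditions: (4-MeC6H4S)2, PBu3, THF, 0 °C to rt
Reagents that add atoms: bis(4-methylphenyl) disulfide, Cc1ccc(SSc2ccc(C)cc2)cc1
Why: Mitsunobu-type thioetherification (disulfide/phosphine) displaces the primary alkoxyphosphonium ion by thiolate in an SN2 step, so the sulfide forms at C17 without allylic transposition or change of alkene geometry.

Step 4
Reactants: 5 (Z)-5-(benzyloxy)-3-methylpent-2-en-1-yl 4-methylphenyl sulfide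
Product: 6 (S)-sulfoxide of 5 (sulfur S-configured; alkene Z)
Conditions: Ti(OiPr)4, diethyl tartrate, H2O (1:2:1, tartrate enantiomer giving S at sulfur), cumene hydroperoxide, CH2Cl2, −25 °C; product kept below 0 °C
Reagents that add atoms: cumene hydroperoxide, CC(C)(OO)c1ccccc1
Why: Kagan–Modena sulfoxidation transfers oxygen to one lone pair of the aryl alkyl sulfide inside the chiral titanium tartrate complex, the tartrate enantiomer being chosen to give the (S)-sulfoxide, the one stereocentre from which all others are relayed.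

Step 5
Reactants: 6 (S)-sulfoxide; 7 2-methylcyclohex-2-en-1-one; 8 phenyl vinyl sulfone
Product: 13 trans-decalone (C4 ketone; 5α-CH3; 10β-H; 9α-CH3; 9β-CH2CH2OBn; 8α-CH2S(O)Tol; 7-SO2Ph), via lithiated sulfoxide 9 (not isolated), via lithium enolate 10 (not isolated), via lithiated sulfone 11 (not isolated), via ring-closed lithio sulfoxide 12 (not isolated)
Conditions: LiN(iPr)2 (1.05 equiv), THF, −78 °C; 7, −78 °C; then 8 (1.0 equiv), DMPU, −78 to −20 °C; aq NH4Cl
Reagents that add atoms: none
Why: Proposed new method: LiN(iPr)2 gives the sulfinyl allyl anion 9, which should add through its γ-carbon (C9) to C10 of enone 7 in a lithium-bridged (sulfinyl O–Li–O=C) chair-like array to give enolate 10; 10 adds at C5 to vinyl sulfone 8, and the α-sulfonyl carbanion 11 closes ring B by conjugate addition of C7 to C8 of the (E)-vinyl sulfoxide that the first addition has just created, giving 12, which is protonated on work-up. The closest known reaction types are the γ-selective conjugate addition of lithiated allylic sulfoxides to cyclic enones with trapping of the enolate, Michael–Michael ring-closure annulations of enolates with vinyl sulfones, and the intramolecular Michael addition of sulfonyl carbanions to vinyl sulfoxides; only their union in one flask is new. Ring B closes in the 6-exo-trig mode through a chair in which C6 and C9 are both equatorial on ring A, so the ring fusion is trans. C9 and C10 are set together by the (Z)-geometry of 6 within the chelated transition state (C20 ends anti to H-10) and their absolute sense by the sulfur stereocentre; C5 is set by attack of the enolate on 8 anti to the bulky C10 substituent; C8 is set in the chair closure with the C17 terminus equatorial and the alkene eclipsing the C9 methyl, away from ring A, which is also the more stable epimer if the last addition is reversible. The step needs γ-1,4 selectivity of 9 (chelation should secure it, and a 1,2-adduct through C17 would converge on 10 by anionic oxy-Cope shift) and ring closure of 11 faster than proton transfer from C3 (favoured by the intramolecular six-membered exo mode, the low temperature and one equivalent of 8); the C7 configuration is irrelevant because the sulfone is removed.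

Step 6
Reactants: 13 trans-decalone
Product: 15 C3=C4 enol triflate of 13, via potassium enolate 14 (not isolated)
Conditions: KN(SiMe3)2 (1.1 equiv), THF, −78 °C; PhNTf2, −78 to 0 °C; aq NH4Cl
Reagents that add atoms: N-phenylbis(trifluoromethanesulfonimide), FC(F)(F)S(=O)(=O)N(c1ccccc1)S(=O)(=O)C(F)(F)F
Why: In this enol triflate formation C3 is the only enolisable position of the C4 ketone (C5 is quaternary) and is more acidic than the C–H bonds next to sulfur, so kinetic deprotonation and O-sulfonylation fix the double bond at C3=C4.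

Step 7
Reactants: 15 enol triflate
Product: 16 4-methyl-Δ3-decalin still carrying 7-SO2Ph, 17-S(O)Tol and 12-OBn
Conditions: Me2Zn, Pd(PPh3)4 (5 mol %), THF, 0 °C to rt
Reagents that add atoms: dimethylzinc, C[Zn]C
Why: Negishi coupling of the enol triflate with Me2Zn under zerovalent palladium installs C18 on C4 and keeps the alkene at C3=C4, the sulfone and sulfoxide being inert to the organozinc reagent.

Step 8
Reactants: 16 bis-sulfur benzyl ether
Product: 17 2-[(1S,2R,4aR,8aR)-1,2,4a,5-tetramethyl-1,2,3,4,4a,7,8,8a-octahydronaphthalen-1-yl]ethanol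
Conditions: Li, NH3(l)/THF, −78 °C; solid NH4Cl
Reagents that add atoms: none
Why: Dissolving-metal (Birch-type) reduction cleaves by electron transfer the alkyl C–S bonds of the aryl sulfone at C7 and the aryl sulfoxide at C17 and the benzyl C–O bond in one operation, while the isolated trisubstituted alkene and the four stereocentres are not affected.

Step 9
Reactants: 17 primary alcohol
Product: 18 (1S,2R,4aR,8aR)-1-(2-iodoethyl)-1,2,4a,5-tetramethyl-1,2,3,4,4a,7,8,8a-octahydronaphthalene
Conditions: I2, PPh3, imidazole, CH2Cl2, 0 °C to rt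
Reagents that add atoms: iodine, [I][I]
Why: Appel-type iodination converts the unhindered primary alcohol into the iodide by SN2 displacement of the alkoxyphosphonium ion.

Step 10
Reactants: 19 4-[(tert-butyldimethylsilyl)oxy]but-2-yn-1-ol
Product: 21 (Z)-4-[(tert-butyldimethylsilyl)oxy]-3-iodobut-2-en-1-ol, via alkenylaluminate 20 (not isolated)
Conditions: NaAlH2(OCH2CH2OMe)2, THF, 0 °C to rt; then I2, THF, −78 to 0 °C
Reagents that add atoms: iodine, [I][I]
Why: Alkoxide-directed trans-hydroalumination of the propargylic alcohol puts aluminium on the carbon distal to the free hydroxyl, and iodinolysis with retention gives the (Z)-vinyl iodide in which iodine is cis to CH2OH and the two CH2O groups are trans.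

Step 11
Reactants: 18 iodide; 21 (Z)-vinyl iodide
Product: 24 (E)-3-[(tert-butyldimethylsilyloxy)methyl]-5-[(1S,2R,4aR,8aR)-1,2,4a,5-tetramethyl-1,2,3,4,4a,7,8,8a-octahydronaphthalen-1-yl]pent-2-en-1-ol, via alkyllithium 22 (not isolated), via lithium borate 23 (not isolated)
Conditions: 18, t-BuLi (2.1 equiv), Et2O, −78 °C; 9-MeO-9-BBN, THF, −78 °C to rt; then 21, PdCl2(dppf) (5 mol %), AsPh3, K3PO4 (3 M aq), DMF, rt
Reagents that add atoms: none
Why: Lithium–iodine exchange and capture by 9-MeO-9-BBN give a B-alkyl borate that transmetallates in a Suzuki–Miyaura coupling with the vinyl iodide with retention at the alkene, so C12 takes the place of iodine, cis to C15.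

Step 12
Reactants: 24 allylic alcohol; 25 docosanoyl chloride
Product: 26 docosanoate of 24 (O16 still silylated)
Conditions: pyridine, DMAP (cat.), CH2Cl2, 0 °C to rt
Reagents that add atoms: none
Why: DMAP-catalysed acylation of the only free hydroxyl (primary, allylic, at C15) with the acid chloride is a standard esterification.

Step 13
Reactants: 26 silyl ether ester
Product: 27 target, (E)-3-(hydroxymethyl)-5-[(1S,2R,4aR,8aR)-1,2,4a,5-tetramethyl-1,2,3,4,4a,7,8,8a-octahydronaphthalen-1-yl]pent-2-en-1-yl docosanoate
Conditions: HF·pyridine, THF/pyridine, 0 °C to rt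
Reagents that add atoms: none
Why: Fluoride-induced cleavage of the primary silyl ether under buffered acidic conditions frees O16 without touching the ester or the ring alkene, and acyl migration is not possible because O15 and O16 lie trans across the C13=C14 bond.

Compound list
1 | 4-(benzyloxy)but-1-yne | C#CCCOCc1ccccc1 | starting material
2 | [4-(benzyloxy)but-1-yn-1-yl]lithium | [Li]C#CCCOCc1ccccc1 | intermediate
3 | 5-(benzyloxy)pent-2-yn-1-ol | OCC#CCCOCc1ccccc1 | intermediate
4 | (Z)-5-(benzyloxy)-3-methylpent-2-en-1-ol | OC/C=C(/C)CCOCc1ccccc1 | intermediate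
5 | (Z)-5-(benzyloxy)-3-methylpent-2-en-1-yl 4-methylphenyl sulfide | Cc1ccc(cc1)SC/C=C(/C)CCOCc1ccccc1 | intermediate
6 | (S)-configured sulfoxide of 5: 1-{[(Z)-5-(benzyloxy)-3-methylpent-2-en-1-yl]sulfinyl}-4-methylbenzene, S at sulfur | Cc1ccc(cc1)[S@@](=O)C/C=C(/C)CCOCc1ccccc1 | intermediate
7 | 2-methylcyclohex-2-en-1-one | CC1=CCCCC1=O | starting material
8 | phenyl vinyl sulfone | C=CS(=O)(=O)c1ccccc1 | starting material
9 | 6 lithiated at C17 (allyl anion) | Cc1ccc(cc1)[S@@](=O)C([Li])/C=C(/C)CCOCc1ccccc1 | intermediate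
10 | lithium C4-enolate of ring A carrying on C10 the quaternary C9 (CH3, CH2CH2OBn, (E)-CH=CH–S(O)Tol) | [Li]OC1=C(C)[C@H](CCC1)[C@@](C)(CCOCc2ccccc2)/C=C/[S@](=O)c2ccc(C)cc2 | intermediate
11 | ring A ketone with C5 quaternary (CH3 and CH2CH(Li)SO2Ph, trans to the C10 substituent) | O=C1CCC[C@H]([C@@](C)(CCOCc2ccccc2)/C=C/[S@](=O)c2ccc(C)cc2)[C@@]1(C)CC([Li])S(=O)(=O)c1ccccc1 | intermediate
12 | ring-closed trans-decalone lithiated at C17 | c1ccccc1COCC[C@@]1(C)[C@H](C([Li])[S@](=O)c2ccc(C)cc2)C(S(=O)(=O)c2ccccc2)C[C@@]2(C)C(=O)CCC[C@H]12 | intermediate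
13 | trans-decalone: C4 ketone, 5α-CH3, 10β-H, 9α-CH3, 9β-CH2CH2OBn, 8α-CH2–S(O)Tol (S at sulfur), 7-SO2Ph (either epimer) | c1ccccc1COCC[C@@]1(C)[C@H](C[S@](=O)c2ccc(C)cc2)C(S(=O)(=O)c2ccccc2)C[C@@]2(C)C(=O)CCC[C@H]12 | intermediate
14 | potassium C3=C4 enolate of 13 | c1ccccc1COCC[C@@]1(C)[C@H](C[S@](=O)c2ccc(C)cc2)C(S(=O)(=O)c2ccccc2)C[C@@]2(C)C(O[K])=CCC[C@H]12 | intermediate
15 | C3=C4 enol triflate of 13 | c1ccccc1COCC[C@@]1(C)[C@H](C[S@](=O)c2ccc(C)cc2)C(S(=O)(=O)c2ccccc2)C[C@@]2(C)C(OS(=O)(=O)C(F)(F)F)=CCC[C@H]12 | intermediate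
16 | 4-methyl-Δ3 analogue of 13 (C18 in place, sulfone, sulfoxide and benzyl ether retained) | c1ccccc1COCC[C@@]1(C)[C@H](C[S@](=O)c2ccc(C)cc2)C(S(=O)(=O)c2ccccc2)C[C@@]2(C)C(C)=CCC[C@H]12 | intermediate
17 | 2-[(1S,2R,4aR,8aR)-1,2,4a,5-tetramethyl-1,2,3,4,4a,7,8,8a-octahydronaphthalen-1-yl]ethanol | OCC[C@@]1(C)[C@H](C)CC[C@@]2(C)C(C)=CCC[C@H]12 | intermediate
18 | (1S,2R,4aR,8aR)-1-(2-iodoethyl)-1,2,4a,5-tetramethyl-1,2,3,4,4a,7,8,8a-octahydronaphthalene | ICC[C@@]1(C)[C@H](C)CC[C@@]2(C)C(C)=CCC[C@H]12 | intermediate
19 | 4-[(tert-butyldimethylsilyl)oxy]but-2-yn-1-ol | OCC#CCO[Si](C)(C)C(C)(C)C | starting material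
20 | sodium cyclic alkoxy(alkenyl)aluminate (Al on C3, ring through O1) | [Na+].COCCO[Al-]1(OCCOC)OCC=C1CO[Si](C)(C)C(C)(C)C | intermediate
21 | (Z)-4-[(tert-butyldimethylsilyl)oxy]-3-iodobut-2-en-1-ol | OC/C=C(I)/CO[Si](C)(C)C(C)(C)C | intermediate
22 | C12 alkyllithium from 18 | [Li]CC[C@@]1(C)[C@H](C)CC[C@@]2(C)C(C)=CCC[C@H]12 | intermediate
23 | lithium B-alkyl-B-methoxy-9-borabicyclo[3.3.1]nonane borate | [Li+].CO[B-]1(CC[C@@]3(C)[C@H](C)CC[C@@]4(C)C(C)=CCC[C@H]34)C2CCCC1CCC2 | intermediate
24 | (E)-3-[(tert-butyldimethylsilyloxy)methyl]-5-[(1S,2R,4aR,8aR)-1,2,4a,5-tetramethyl-1,2,3,4,4a,7,8,8a-octahydronaphthalen-1-yl]pent-2-en-1-ol | OC/C=C(/CO[Si](C)(C)C(C)(C)C)CC[C@@]1(C)[C@H](C)CC[C@@]2(C)C(C)=CCC[C@H]12 | intermediate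
25 | docosanoyl chloride | CCCCCCCCCCCCCCCCCCCCCC(=O)Cl | starting material
26 | docosanoate of 24 | CCCCCCCCCCCCCCCCCCCCCC(=O)OC/C=C(/CO[Si](C)(C)C(C)(C)C)CC[C@@]1(C)[C@H](C)CC[C@@]2(C)C(C)=CCC[C@H]12 | intermediate
27 | (E)-3-(hydroxymethyl)-5-[(1S,2R,4aR,8aR)-1,2,4a,5-tetramethyl-1,2,3,4,4a,7,8,8a-octahydronaphthalen-1-yl]pent-2-en-1-yl docosanoate | CCCCCCCCCCCCCCCCCCCCCC(=O)OC/C=C(/CO)CC[C@@]1(C)[C@H](C)CC[C@@]2(C)C(C)=CCC[C@H]12 | target

Total step count: 13. Longest linear sequence: 12 steps (steps 1 to 9, then 11, 12 and 13); step 10 makes the second fragment.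

Steps most likely to fail

Step 5 (Proposed new method). Proton transfer from C3 to the C7 carbanion, or sluggish addition of the hindered enolate to the vinyl sulfone, may outrun the ring closure, so that ring B does not close in the flask. Fallback, from 6, 7 and 8: the two intermolecular additions are run as in step 5 but the mixture is quenched at −78 °C, which should give the open-chain ketone F1. F1 is converted into the enol triflate F2 (KN(SiMe3)2, PhNTf2) and then into the methylcyclohexene F3 (Me2Zn, Pd(PPh3)4). Only then, with no ketone left to compete, is the sulfone deprotonated (LiN(iPr)2, THF, −78 to 0 °C) for the 6-exo-trig Michael closure onto the vinyl sulfoxide. This returns to the route at 16.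

Step 4. Oxygen transfer may be incompletely face-selective, and the allylic sulfoxide may lose sulfur and alkene configuration through the reversible Mislow–Evans shift. Fallback, from 5: oxidation with NaIO4 (MeOH/H2O, 0 °C) to the racemic sulfoxide, then separation of the enantiomers by preparative chromatography on a chiral stationary phase below 10 °C. This gives 6 beside its mirror image, the (R)-sulfoxide F4, and returns to the route at 6.

Step 8. The sulfinyl group may be cleaved on the aryl side or only in part, leaving sulfur on C17, while the sulfone and the benzyl ether cleave cleanly. Fallback, from 16: the sulfoxide is oxidised to the sulfone with H2O2 and (NH4)6Mo7O24 (cat.) in EtOH, giving the bis-sulfone F5. Both sulfones are removed with sodium amalgam Na(Hg) and Na2HPO4 in MeOH at −20 °C, giving the benzyl ether F6. The benzyl group is then removed with lithium naphthalenide LiC10H8 in THF at −25 °C, which returns to the route at 17.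

Further compounds
F1 | step 5 | open-chain ketone: ring A C4 ketone with C5 (CH3, CH2CH2SO2Ph) and C10 carrying C9 (CH3, CH2CH2OBn, (E)-CH=CH–S(O)Tol) | O=C1CCC[C@H]([C@@](C)(CCOCc2ccccc2)/C=C/[S@](=O)c2ccc(C)cc2)[C@@]1(C)CCS(=O)(=O)c1ccccc1
F2 | step 5 | C3=C4 enol triflate of F1 | FC(F)(F)S(=O)(=O)OC1=CCC[C@H]([C@@](C)(CCOCc2ccccc2)/C=C/[S@](=O)c2ccc(C)cc2)[C@@]1(C)CCS(=O)(=O)c1ccccc1
F3 | step 5 | 4-methylcyclohex-3-ene analogue of F1 (C18 in place) | CC1=CCC[C@H]([C@@](C)(CCOCc2ccccc2)/C=C/[S@](=O)c2ccc(C)cc2)[C@@]1(C)CCS(=O)(=O)c1ccccc1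
F4 | step 4 | (R)-configured enantiomer of sulfoxide 6 | Cc1ccc(cc1)[S@](=O)C/C=C(/C)CCOCc1ccccc1
F5 | step 8 | bis-sulfone: 16 with the C17 sulfoxide oxidised to the sulfone | c1ccccc1COCC[C@@]1(C)[C@H](CS(=O)(=O)c2ccc(C)cc2)C(S(=O)(=O)c2ccccc2)C[C@@]2(C)C(C)=CCC[C@H]12
F6 | step 8 | benzyl ether of 17 | c1ccccc1COCC[C@@]1(C)[C@H](C)CC[C@@]2(C)C(C)=CCC[C@H]12
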